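The route rests on disconnecting ring A and ring C of the flavone at C4a–C8a and O1–C2. Ring A is a phloroglucinol with oxygen on C5, C7 and C8a and the acyl carbon C4 on C4a, the pattern left by a Claisen fold of a C4-to-C8a tetraketide. In one operation a magnesium-templated Claisen closure builds ring A and a freed ortho phenoxide expels methoxide from C2 to close ring C. The precursor is an (R)-2,3-dihydro-1-benzoxepine (ring B, oxepine and stereocentre in place) whose C4 carries the 3,5,7-trioxoheptanoate chain and whose C5 (flavone C2) is a methyl enol ether; the phenol is MOM-protected and the carbinol silylated.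

Key step: step 10

Remark: the core is numbered as a flavone (O1, C2–C4, C4a, C5–C8, C8a; ring B primed); 8, 13 and 14 are keto–enol mixtures drawn as one tautomer, and enolates or other conjugate bases formed in the flask are counted with their parent compounds.

Step 1
Reactants: 1 methyl 2,4-dihydroxybenzoate
Product: 2 methyl 2-hydroxy-4-(methoxymethoxy)benzoate
Conditions: MOMCl (1.1 equiv), iPr2NEt, CH2Cl2, 0 °C to rt
Reagents that add atoms: chloromethyl methyl ether, COCCl
Why: Williamson-type O-alkylation under a mild amine base should take only the 4-hydroxyl, because the 2-hydroxyl is locked in a hydrogen bond to the ester carbonyl and is the less acidic and less accessible of the two.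

Step 2
Reactants: 3 2-methylbut-3-en-2-ol
Product: 4 methyl 5-methylhex-4-enoate
Conditions: MeC(OMe)3 (4 equiv), EtCO2H (cat.), sealed vessel, 130 °C
Reagents that add atoms: trimethyl orthoacetate, CC(OC)(OC)OC
Why: Johnson–Claisen rearrangement: the mixed ketene acetal formed from the tertiary allylic alcohol undergoes a [3,3]-sigmatropic shift that installs the CH2CO2Me unit and leaves the trisubstituted Me2C=CH alkene.

Step 3
Reactants: 4 methyl 5-methylhex-4-enoate
Product: 5 methyl 3-[(2S)-3,3-dimethyloxiran-2-yl]propanoate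
Conditions: L-fructose-derived Shi ketone (0.3 equiv), KHSO5 (Oxone), K2CO3, Bu4NHSO4 (cat.), MeCN–CH2(OMe)2–aq. Na2B4O7 (pH 10.5), 0 °C
Reagents that add atoms: potassium peroxymonosulfate, [K+].[O-]S(=O)(=O)OO
Why: Shi asymmetric epoxidation: the chiral dioxirane transfers oxygen through a spiro transition state to one face of the trisubstituted alkene, and the L-fructose-derived ketone is chosen because, by the established model, the D-fructose-derived one delivers the (R)-oxirane carbon with Me2C=CH–CH2R alkenes, so its mirror image should set the (2S) centre.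

Step 4
Reactants: 2 methyl 2-hydroxy-4-(methoxymethoxy)benzoate, 5 methyl 3-[(2S)-3,3-dimethyloxiran-2-yl]propanoate
Product: 6 methyl (4R)-5-hydroxy-4-[2-(methoxycarbonyl)-5-(methoxymethoxy)phenoxy]-5-methylhexanoate
Conditions: 5 (1.3 equiv), Cs2CO3 (0.3 equiv), DMF, 90–100 °C
Reagents that add atoms: none
Why: Base-catalysed SN2 opening of the epoxide by the phenoxide occurs at the less substituted oxirane carbon with inversion, which turns the (2S)-oxirane centre into the (4R)-aryloxy centre that is carried unchanged to the target; the sub-stoichiometric base lets the phenol reprotonate the tertiary alkoxide at once and so disfavours δ-lactonisation.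

Step 5
Reactants: 6 methyl (4R)-5-hydroxy-4-[2-(methoxycarbonyl)-5-(methoxymethoxy)phenoxy]-5-methylhexanoate
Product: 7 methyl (4R)-4-[2-(methoxycarbonyl)-5-(methoxymethoxy)phenoxy]-5-methyl-5-[(triethylsilyl)oxy]hexanoate
Conditions: TESOTf (1.2 equiv), 2,6-lutidine, CH2Cl2, −78 °C
Reagents that add atoms: triethylsilyl trifluoromethanesulfonate, CC[Si](CC)(CC)OS(=O)(=O)C(F)(F)F
Why: Silylation with a silyl triflate and a hindered pyridine base is fast even for tertiary alcohols at −78 °C, where the aryl MOM acetal is not activated, and it removes the hydroxyl that could lactonise or transacylate under the strongly basic conditions that follow.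

Step 6
Reactants: 7 methyl (4R)-4-[2-(methoxycarbonyl)-5-(methoxymethoxy)phenoxy]-5-methyl-5-[(triethylsilyl)oxy]hexanoate
Product: 8 methyl (2R)-8-(methoxymethoxy)-5-oxo-2-{2-[(triethylsilyl)oxy]propan-2-yl}-2,3,4,5-tetrahydro-1-benzoxepine-4-carboxylate
Conditions: KOtBu (2.5 equiv), THF, 0 to 50 °C; AcOH
Reagents that add atoms: none
Why: Dieckmann condensation: only the aliphatic ester can enolise, its enolate attacks the aryl ester (7-exo-trig) and the equilibrium is drawn forward by deprotonation of the β-keto ester, while the C2 stereocentre carries no acidic hydrogen and is not touched.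

Step 7
Reactants: 8 methyl (2R)-8-(methoxymethoxy)-5-oxo-2-{2-[(triethylsilyl)oxy]propan-2-yl}-2,3,4,5-tetrahydro-1-benzoxepine-4-carboxylate
Product: 9 methyl (2R)-5-methoxy-8-(methoxymethoxy)-2-{2-[(triethylsilyl)oxy]propan-2-yl}-2,3-dihydro-1-benzoxepine-4-carboxylate
Conditions: KOtBu (1.1 equiv), THF–DMPU, 0 °C; Me2SO4 (1.3 equiv), 0 °C to rt
Reagents that add atoms: dimethyl sulfate, COS(=O)(=O)OC
Why: O-Alkylation of a β-keto ester enolate: the dissociated potassium enolate in a dipolar aprotic medium reacts with the hard electrophile dimethyl sulfate at oxygen, helped by the tertiary, hindered C4 and by conjugation of the enolate oxygen with the aryl ring, to give the vinylogous carbonate.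

Step 8
Reactants: 9 methyl (2R)-5-methoxy-8-(methoxymethoxy)-2-{2-[(triethylsilyl)oxy]propan-2-yl}-2,3-dihydro-1-benzoxepine-4-carboxylate
Product: 10 (2R)-5-methoxy-8-(methoxymethoxy)-2-{2-[(triethylsilyl)oxy]propan-2-yl}-2,3-dihydro-1-benzoxepine-4-carboxylic acid
Conditions: LiOH·H2O (5 equiv), THF–MeOH–H2O, 50 °C; aq. citric acid to pH 4, 0 °C
Reagents that add atoms: lithium hydroxide, [Li+].[OH-]
Why: Ester saponification (BAc2) should leave the enol ether intact because its β-carbon is tetrasubstituted and deactivated by the methoxy and electron-rich aryl donors, as in the hydrolysis of β-methoxyacrylate esters, and buffered acidification spares the acetal and the silyl ether.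

Step 9
Reactants: 10 (2R)-5-methoxy-8-(methoxymethoxy)-2-{2-[(triethylsilyl)oxy]propan-2-yl}-2,3-dihydro-1-benzoxepine-4-carboxylic acid, 11 methyl 3,5-dioxohexanoate
Product: 13 methyl 7-[(2R)-5-methoxy-8-(methoxymethoxy)-2-{2-[(triethylsilyl)oxy]propan-2-yl}-2,3-dihydro-1-benzoxepin-4-yl]-3,5,7-trioxoheptanoate, via acyl imidazolide 12 (not isolated)
Conditions: 10, CDI (1.1 equiv), THF, rt, CO2 purged; added at −78 °C to 11 (3.5 equiv) pretreated with LiN(iPr)2 (10.5 equiv), THF, −78 to 0 °C; then to −30 °C; AcOH
Reagents that add atoms: none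
Why: Acylation of a β-dicarbonyl polyanion: the terminal carbanion of the trilithio derivative of 11 is its most basic and nucleophilic site and is C-acylated by the acyl imidazolide at the activated carbonyl and not at the hindered enol-ether carbon, the excess trianion absorbing the protons of imidazole and of the more acidic product.

Step 10
Reactants: 13 methyl 7-[(2R)-5-methoxy-8-(methoxymethoxy)-2-{2-[(triethylsilyl)oxy]propan-2-yl}-2,3-dihydro-1-benzoxepin-4-yl]-3,5,7-trioxoheptanoate
Product: 15 (R)-5,7-dihydroxy-4′-(methoxymethoxy)flavone bridged from C3 to O2′ by CH2–CH[C(CH3)2OSiEt3] (the 4′-O-MOM O-TES 6,8-bisdesprenyl form of 18), via acylphloroglucinol ketone 14 (not isolated)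
Conditions: Mg(OMe)2 (8 equiv), MeOH, rt then 60 °C; cold 0.5 M HCl to pH 5
Reagents that add atoms: none
Why: Excess Mg(OMe)2 converts the 3,5,7-triketo ester into a magnesium-chelated polyenolate in which the C4a carbanion adds to the ester carbonyl C8a (6-exo-trig); loss of methoxide and enolisation give ring A as the acylphloroglucinol 14, a Claisen cyclisation of a triketo ester that is the laboratory counterpart of the chalcone-synthase fold. Either of the two equivalent ortho phenoxides of 14 (the C5 and C8a oxygens are interchanged by rotation about C4–C4a) then adds to C2 of the β-methoxy enone (6-endo-trig conjugate addition) and methoxide is eliminated, closing ring C as in chromone syntheses from o-hydroxyaryl β-alkoxy enones. No stereocentre is formed, and the existing C–O centre, which has no acidic hydrogen and is remote from every enolisable position, is untouched. The step needs C-acylation (C4a to C8a) to beat the aldol mode (C8 to C4) and closures through enolate oxygen: C4 is a hindered, electron-rich vinylogous ester carbonyl and so a poor aldol acceptor, and magnesium chelation ties up the enolate oxygens and favours carbon attack on the ester. The silyl ether and the MOM acetal are inert to methoxide.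

Step 11
Reactants: 15 (R)-5,7-dihydroxy-4′-(methoxymethoxy)flavone bridged from C3 to O2′ by CH2–CH[C(CH3)2OSiEt3]
Product: 16 6,8-diiodo derivative of 15
Conditions: NIS (2.05 equiv), DMF, 0 °C to rt, dark
Reagents that add atoms: N-iodosuccinimide, O=C1CCC(=O)N1I
Why: Electrophilic aromatic iodination: C6 and C8 are the only free positions of ring A and each lies ortho or para to three oxygen substituents, whereas ring B carries only ether oxygens and is not attacked by NIS without acid.

Step 12
Reactants: 16 6,8-diiodo derivative of 15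
Product: 17 6,8-bis(3-methylbut-2-enyl) derivative of 15 (the 4′-O-MOM O-TES form of 18)
Conditions: tributyl(3-methylbut-2-enyl)stannane (3 equiv), Pd(PPh3)4 (10 mol %), DMF, 90 °C
Reagents that add atoms: tributyl(3-methylbut-2-enyl)stannane, CCCC[Sn](CCCC)(CCCC)CC=C(C)C
Why: Twofold Stille coupling: oxidative addition of zerovalent palladium into each aryl–iodine bond, transfer of the prenyl group from tin and reductive elimination at the unsubstituted allyl terminus should give the linear 3-methylbut-2-enyl groups, and the neutral conditions tolerate the free phenols, the acetal and the silyl ether.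

Step 13
Reactants: 17 6,8-bis(3-methylbut-2-enyl) derivative of 15
Product: 18 target: (R)-5,7,4′-trihydroxy-6,8-bis(3-methylbut-2-enyl)flavone bridged from C3 to O2′ by CH2–CH[C(CH3)2OH]
Conditions: HCl (1.25 M in MeOH), rt
Reagents that add atoms: none
Why: Acid-catalysed methanolysis cleaves the MOM acetal and the tertiary triethylsilyl ether in one operation under conditions mild enough that the prenyl groups flanked by phenols should not cyclise to chromans, and the stereocentre is not involved.

Compound list
1 | methyl 2,4-dihydroxybenzoate | COC(=O)c1ccc(O)cc1O | starting material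
2 | methyl 2-hydroxy-4-(methoxymethoxy)benzoate | COCOc1ccc(C(=O)OC)c(O)c1 | intermediate
3 | 2-methylbut-3-en-2-ol | CC(C)(O)C=C | starting material
4 | methyl 5-methylhex-4-enoate | COC(=O)CCC=C(C)C | intermediate
5 | methyl 3-[(2S)-3,3-dimethyloxiran-2-yl]propanoate | COC(=O)CC[C@@H]1OC1(C)C | intermediate
6 | methyl (4R)-5-hydroxy-4-[2-(methoxycarbonyl)-5-(methoxymethoxy)phenoxy]-5-methylhexanoate | COC(=O)CC[C@H](C(C)(C)O)Oc1cc(OCOC)ccc1C(=O)OC | intermediate
7 | methyl (4R)-4-[2-(methoxycarbonyl)-5-(methoxymethoxy)phenoxy]-5-methyl-5-[(triethylsilyl)oxy]hexanoate | COC(=O)CC[C@H](C(C)(C)O[Si](CC)(CC)CC)Oc1cc(OCOC)ccc1C(=O)OC | intermediate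
8 | methyl (2R)-8-(methoxymethoxy)-5-oxo-2-{2-[(triethylsilyl)oxy]propan-2-yl}-2,3,4,5-tetrahydro-1-benzoxepine-4-carboxylate (C4 epimers and enol) | COC(=O)C1C[C@H](C(C)(C)O[Si](CC)(CC)CC)Oc2cc(OCOC)ccc2C1=O | intermediate
9 | methyl (2R)-5-methoxy-8-(methoxymethoxy)-2-{2-[(triethylsilyl)oxy]propan-2-yl}-2,3-dihydro-1-benzoxepine-4-carboxylate | COC(=O)C1=C(OC)c2ccc(OCOC)cc2O[C@@H](C(C)(C)O[Si](CC)(CC)CC)C1 | intermediate
10 | (2R)-5-methoxy-8-(methoxymethoxy)-2-{2-[(triethylsilyl)oxy]propan-2-yl}-2,3-dihydro-1-benzoxepine-4-carboxylic acid | OC(=O)C1=C(OC)c2ccc(OCOC)cc2O[C@@H](C(C)(C)O[Si](CC)(CC)CC)C1 | intermediate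
11 | methyl 3,5-dioxohexanoate | COC(=O)CC(=O)CC(C)=O | starting material
12 | 1H-imidazol-1-yl ketone (acyl imidazolide) of acid 10 | O=C(n1ccnc1)C1=C(OC)c2ccc(OCOC)cc2O[C@@H](C(C)(C)O[Si](CC)(CC)CC)C1 | intermediate
13 | methyl 7-[(2R)-5-methoxy-8-(methoxymethoxy)-2-{2-[(triethylsilyl)oxy]propan-2-yl}-2,3-dihydro-1-benzoxepin-4-yl]-3,5,7-trioxoheptanoate | COC(=O)CC(=O)CC(=O)CC(=O)C1=C(OC)c2ccc(OCOC)cc2O[C@@H](C(C)(C)O[Si](CC)(CC)CC)C1 | intermediate
14 | [(2R)-5-methoxy-8-(methoxymethoxy)-2-{2-[(triethylsilyl)oxy]propan-2-yl}-2,3-dihydro-1-benzoxepin-4-yl](2,4,6-trihydroxyphenyl)methanone | O=C(c1c(O)cc(O)cc1O)C1=C(OC)c2ccc(OCOC)cc2O[C@@H](C(C)(C)O[Si](CC)(CC)CC)C1 | intermediate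
15 | (R)-5,7-dihydroxy-4′-(methoxymethoxy)flavone bridged from C3 to O2′ by CH2–CH[C(CH3)2OSiEt3] | O=c1c2c(O)cc(O)cc2oc2c1C[C@H](C(C)(C)O[Si](CC)(CC)CC)Oc1cc(OCOC)ccc1-2 | intermediate
16 | 6,8-diiodo derivative of 15 | O=c1c2c(O)c(I)c(O)c(I)c2oc2c1C[C@H](C(C)(C)O[Si](CC)(CC)CC)Oc1cc(OCOC)ccc1-2 | intermediate
17 | 6,8-bis(3-methylbut-2-enyl) derivative of 15 | CC(C)=CCc1c(O)c(CC=C(C)C)c2oc3c(c(=O)c2c1O)C[C@H](C(C)(C)O[Si](CC)(CC)CC)Oc1cc(OCOC)ccc1-3 | intermediate
18 | (R)-5,7,4′-trihydroxy-6,8-bis(3-methylbut-2-enyl)flavone bridged from C3 to O2′ by CH2–CH[C(CH3)2OH] (CNP0328977.2) | CC(C)=CCc1c(O)c(CC=C(C)C)c2oc3c(c(=O)c2c1O)C[C@H](C(C)(C)O)Oc1cc(O)ccc1-3 | target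

Total step count: 13. Longest linear sequence: 12 steps (steps 2 to 13, from 3 to 18).

Steps most likely to fail

Step 10. The polyketone may fold in the wrong sense (aldol closure from C8 onto C4, or attack of the C5 enolate oxygen on C2 before the carbocycle exists), or the chain may be cut by retro-Claisen methanolysis. The fallback brings ring A in intact instead of folding it. It sets out from 10 through its imidazolide 12. This is acylated at −78 °C in THF by 2,4,6-tris(benzyloxy)phenyllithium F1, generated from 2-bromo-1,3,5-tris(benzyloxy)benzene with n-BuLi, to give the tris(benzyloxy)phenyl ketone F2. Hydrogenolysis (H2, Pd/C, EtOAc) should free the three phenols to give 14, and brief treatment with K2CO3 in MeOH closes ring C, so the route is rejoined at 15.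

Step 9. Proton transfer from liberated imidazole or from the acidic product may quench the trianion, and the unmasked tetracarbonyl chain may cyclise during work-up. The fallback builds the chain with its ester end masked. It sets out from 12, which acylates the dilithio dianion of 2,2-dimethyl-6-(2-oxopropyl)-4H-1,3-dioxin-4-one F3 (made by C-acetylation of the lithium dienolate of 2,2,6-trimethyl-4H-1,3-dioxin-4-one with N-acetylimidazole) to give the diketo-dioxinone F4. Heating F4 in toluene with MeOH at 110 °C should expel acetone by a retro-hetero-Diels–Alder reaction, and the acylketene is trapped as the methyl ester, so the route is rejoined at 13 directly before the key step.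

Step 4. The hydrogen-bonded, ortho-substituted phenoxide may open the hindered epoxide so slowly that loss of the epoxide or lactonisation of the product overtakes ether formation. The fallback uses a phenoxide without the ortho ester and adds the ester carbon afterwards. It sets out from 5, which is opened under the same base catalysis by 2-iodo-5-(methoxymethoxy)phenol F5 (from 3-(methoxymethoxy)phenol with I2 and NaHCO3) to give the iodoaryl ether F6. Silylation as in step 5 gives the triethylsilyl ether F7. Methoxycarbonylation (PdCl2(PPh3)2, CO, MeOH, Et3N, DMF, 70 °C) then installs the aryl ester, and the route is rejoined at 7.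

Further compounds
F1 | step 10 | 2,4,6-tris(benzyloxy)phenyllithium | [Li]c1c(OCc2ccccc2)cc(OCc2ccccc2)cc1OCc1ccccc1
F2 | step 10 | [(2R)-5-methoxy-8-(methoxymethoxy)-2-{2-[(triethylsilyl)oxy]propan-2-yl}-2,3-dihydro-1-benzoxepin-4-yl][2,4,6-tris(benzyloxy)phenyl]methanone | O=C(c1c(OCc2ccccc2)cc(OCc2ccccc2)cc1OCc1ccccc1)C1=C(OC)c2ccc(OCOC)cc2O[C@@H](C(C)(C)O[Si](CC)(CC)CC)C1
F3 | step 9 | 2,2-dimethyl-6-(2-oxopropyl)-4H-1,3-dioxin-4-one | CC(=O)CC1=CC(=O)OC(C)(C)O1
F4 | step 9 | 6-{4-[(2R)-5-methoxy-8-(methoxymethoxy)-2-{2-[(triethylsilyl)oxy]propan-2-yl}-2,3-dihydro-1-benzoxepin-4-yl]-2,4-dioxobutyl}-2,2-dimethyl-4H-1,3-dioxin-4-one | CC1(C)OC(=O)C=C(CC(=O)CC(=O)C2=C(OC)c3ccc(OCOC)cc3O[C@@H](C(C)(C)O[Si](CC)(CC)CC)C2)O1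
F5 | step 4 | 2-iodo-5-(methoxymethoxy)phenol | COCOc1ccc(I)c(O)c1
F6 | step 4 | methyl (4R)-5-hydroxy-4-[2-iodo-5-(methoxymethoxy)phenoxy]-5-methylhexanoate | COC(=O)CC[C@H](C(C)(C)O)Oc1cc(OCOC)ccc1I
F7 | step 4 | methyl (4R)-4-[2-iodo-5-(methoxymethoxy)phenoxy]-5-methyl-5-[(triethylsilyl)oxy]hexanoate | COC(=O)CC[C@H](C(C)(C)O[Si](CC)(CC)CC)Oc1cc(OCOC)ccc1I
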